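**Assumption:** the target SMILES has no stereocentre and no stereodescriptor, so the ring E–ring F biaryl axis is left uncontrolled (formed as the racemate) and the route delivers the constitution given.

**Retrosynthetic overview**
1. Global dealkylation is last; before it, the ring D–O–ring E ether is cut, giving a pentacyclic A–B–C–D phenol and an E–F–G–H aryl bromide (Ullmann union).
2. Ring A comes off as an arylboronic acid (Chan–Lam). The furan C–O bond is opened (oxidative oxa-Michael), then the ring B–ring C carbon–carbon bond: the key intermolecular Michael addition of a dibenzodioxin phenol (rings C–D) to 2-methoxy-1,4-benzoquinone (ring B).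
3. The dibenzodioxin comes from 2,6-dibromo-3,5-dimethoxybenzaldehyde (ring D) and a 4-bromo-3-hydroxyacetophenone (ring C): Ullmann ether, Baeyer–Villiger, intramolecular SNAr. A second Baeyer–Villiger turns the acetyl group into the nucleophilic phenol.
4. E–F–G–H: a symmetric 2,2'-dibromobiaryl (Ullmann homocoupling) is mono-etherified with a G–H phenol made by Ullmann coupling and Baeyer–Villiger oxidation.
5. Ring-forming order: dioxin ring (between C and D), then the B–C bond, then the furan ring; rings A and E–H are attached afterwards through ether bonds.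

**Labels for the pentacyclic core:** rings B/C use dibenzofuran numbering (C-1 to C-4 on ring B, C-4 next to the furan O; C-6 to C-9 on ring C, C-6 next to the furan O). Ring D is joined through the oxygens on C-8 and C-9.

## Route

Step 1
Reactants: 1 3,5-dimethoxybenzaldehyde
Product: 2 2,6-dibromo-3,5-dimethoxybenzaldehyde
Conditions: Br2 (2.2 equiv), AcOH, rt
Reagents that add atoms: bromine BrBr
Why: Electrophilic aromatic bromination puts each bromine ortho to the formyl group, para to one methoxy and ortho to the other, the position between the two methoxy groups being the least reactive.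

Step 2
Reactants: 3 4-bromo-3,5-dimethoxybenzoic acid
Product: 6 1-(4-bromo-3,5-dimethoxyphenyl)ethanone, via lithium carboxylate 4 (not isolated), via dilithium gem-diolate 5 (not isolated)
Conditions: MeLi (2.2 equiv), THF, 0 °C to rt; then aq. HCl, 0 °C
Reagents that add atoms: methyllithium [Li]C
Why: Addition of methyllithium to the lithium carboxylate gives a dilithium gem-diolate that collapses to the methyl ketone only on acidic work-up, so over-addition is avoided and an acetyl group (a latent phenol that is inert to peracid until ring C becomes electron-rich) is installed.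

Step 3
Reactants: 6 1-(4-bromo-3,5-dimethoxyphenyl)ethanone
Product: 7 1-(4-bromo-3,5-dihydroxyphenyl)ethanone
Conditions: BBr3 (3 equiv), CH2Cl2, −78 °C to rt; H2O
Reagents that add atoms: none
Why: Lewis-acid ether cleavage with BBr3 removes both methyl groups while the aryl bromide and the ketone survive.

Step 4
Reactants: 7 1-(4-bromo-3,5-dihydroxyphenyl)ethanone
Product: 8 1-(4-bromo-3-hydroxy-5-isopropoxyphenyl)ethanone
Conditions: 2-iodopropane (1.0 equiv), K2CO3 (1.1 equiv), DMF, 50 °C (unreacted 7 recycled)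
Reagents that add atoms: 2-iodopropane CC(C)I
Why: Williamson etherification with one equivalent of alkyl iodide desymmetrises the resorcinol statistically, and the bulky isopropyl group later shields the neighbouring ring C carbon.

Step 5
Reactants: 2 2,6-dibromo-3,5-dimethoxybenzaldehyde (3 equiv); 8 1-(4-bromo-3-hydroxy-5-isopropoxyphenyl)ethanone
Product: 9 2-(5-acetyl-2-bromo-3-isopropoxyphenoxy)-6-bromo-3,5-dimethoxybenzaldehyde
Conditions: CuI (10 mol%), N,N-dimethylglycine·HCl (30 mol%), Cs2CO3, 1,4-dioxane, 90 °C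
Reagents that add atoms: none
Why: Ullmann diaryl ether coupling in which the carbon–bromine bonds of 2 are activated by the ortho formyl group whereas the bromide of 8 sits on an electron-rich phenoxide ring, and excess 2 limits the reaction to one of its two equivalent bromides.

Step 6
Reactants: 9 2-(5-acetyl-2-bromo-3-isopropoxyphenoxy)-6-bromo-3,5-dimethoxybenzaldehyde
Product: 11 2-(5-acetyl-2-bromo-3-isopropoxyphenoxy)-6-bromo-3,5-dimethoxyphenol, via aryl formate 10 (not isolated)
Conditions: mCPBA (1.3 equiv), CH2Cl2, 0 °C to rt; then K2CO3 (0.2 equiv), MeOH, 0 °C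
Reagents that add atoms: 3-chloroperoxybenzoic acid OOC(=O)c1cccc(Cl)c1
Why: Baeyer–Villiger oxidation is chemoselective for the aldehyde, whose aryl group carries an ortho aryloxy donor, over the electron-poor aryl methyl ketone, and methanolysis of the formate frees the ring D phenol.

Step 7
Reactants: 11 2-(5-acetyl-2-bromo-3-isopropoxyphenoxy)-6-bromo-3,5-dimethoxyphenol
Product: 12 1-(6-bromo-4-isopropoxy-7,9-dimethoxydibenzo[b,e][1,4]dioxin-2-yl)ethanone
Conditions: Cs2CO3 (1.5 equiv), DMF, 100 °C
Reagents that add atoms: none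
Why: Intramolecular SNAr in which the ring D phenoxide displaces the ring C bromide para to the acetyl group through a six-membered transition state, closing the dibenzodioxin with unambiguous regiochemistry.

Step 8
Reactants: 12 1-(6-bromo-4-isopropoxy-7,9-dimethoxydibenzo[b,e][1,4]dioxin-2-yl)ethanone
Product: 14 6-bromo-4-isopropoxy-7,9-dimethoxydibenzo[b,e][1,4]dioxin-2-ol, via aryl acetate 13 (not isolated)
Conditions: mCPBA (2.5 equiv), TFA (cat.), CH2Cl2, 0 °C to rt; then K2CO3 (0.2 equiv), MeOH, rt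
Reagents that add atoms: 3-chloroperoxybenzoic acid OOC(=O)c1cccc(Cl)c1
Why: In this second Baeyer–Villiger oxidation the now electron-rich, para-oxygenated aryl group migrates in preference to methyl, and methanolysis of the acetate unmasks the ring C phenol.

Step 9
Reactants: 14 6-bromo-4-isopropoxy-7,9-dimethoxydibenzo[b,e][1,4]dioxin-2-ol; 15 2-methoxy-1,4-benzoquinone (1.1 equiv)
Product: 16 2-(6-bromo-2-hydroxy-4-isopropoxy-7,9-dimethoxydibenzo[b,e][1,4]dioxin-1-yl)-5-methoxybenzene-1,4-diol
Conditions: diphenyl phosphate (10 mol%), CH2Cl2/HFIP 4:1, 0 °C to rt, N2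
Reagents that add atoms: none
Why: Brønsted-acid-catalysed Michael addition of the phenol through its ortho carbon to the quinone followed by tautomerisation, in which the quinone is attacked at C-5 (para to OMe) and the phenol reacts at the ring carbon para to the isopropoxy group (the other ortho carbon is shielded by that group and is para only to a weaker aryloxy donor), forging the ring B–ring C bond without creating a stereocentre.

Step 10
Reactants: 16 2-(6-bromo-2-hydroxy-4-isopropoxy-7,9-dimethoxydibenzo[b,e][1,4]dioxin-1-yl)-5-methoxybenzene-1,4-diol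
Product: 19 pentacyclic B–C–D hydroquinone (1,4-di-OH; 3-OMe; 7-O-iPr; ring D bromide), via aryl-quinone 17 (not isolated), via dibenzofuran-1,4-dione 18 (not isolated)
Conditions: Ag2O (4 equiv), K2CO3 (0.2 equiv), MeCN, rt; filter; then aq. Na2S2O4, EtOAc, rt
Reagents that add atoms: none
Why: Ag2O oxidises the hydroquinone to the aryl-quinone, whose ortho phenol closes the furan by intramolecular oxa-Michael addition, and the over-oxidised dibenzofurandione that results is returned to the hydroquinone by dithionite.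

Step 11
Reactants: 19 pentacyclic B–C–D hydroquinone
Product: 20 1-O-benzyl ether of 19 (4-OH free)
Conditions: BnBr (1.05 equiv), K2CO3 (1.1 equiv), degassed DMF, 0 °C
Reagents that add atoms: benzyl bromide BrCc1ccccc1
Why: Williamson benzylation takes place at the less hindered hydroxyl next to the biaryl carbon, because the other hydroxyl is flanked by the methoxy group and the furan oxygen and is hydrogen-bonded to the methoxy group.

Step 12
Reactants: 20 1-O-benzyl ether of 19; 21 3,5-dimethoxyphenylboronic acid (3 equiv)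
Product: 22 4-O-(3,5-dimethoxyphenyl) ether of 20 (rings A–D bromide)
Conditions: Cu(OAc)2 (1 equiv), pyridine (5 equiv), 4 Å MS, CH2Cl2, O2 (1 atm), rt
Reagents that add atoms: none
Why: Chan–Lam oxidative coupling arylates the hindered phenol at room temperature and leaves the aryl bromide of ring D untouched.

Step 13
Reactants: 22 rings A–D bromide
Product: 25 rings A–D phenol (ring D OH in place of Br), via aryllithium 23 (not isolated), via lithium aryltrimethoxyborate 24 (not isolated)
Conditions: n-BuLi (1.1 equiv), THF, −78 °C; B(OMe)3 (2 equiv), −78 to 0 °C; then AcOH (1.1 equiv), 30% H2O2, 0 °C to rt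
Reagents that add atoms: hydrogen peroxide OO
Why: Bromine–lithium exchange is faster than any ortho-metalation at −78 °C, and borylation followed by peroxide oxidation converts the aryllithium into the phenol.

Step 14
Reactants: 26 1-bromo-3,5-dimethoxybenzene
Product: 27 1-bromo-2-iodo-3,5-dimethoxybenzene
Conditions: NIS (1.05 equiv), TFA (10 mol%), MeCN, rt
Reagents that add atoms: N-iodosuccinimide O=C1CCC(=O)N1I
Why: Electrophilic iodination occurs ortho to bromine and para to a methoxy group, the position between the two methoxy groups being disfavoured.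

Step 15
Reactants: 27 1-bromo-2-iodo-3,5-dimethoxybenzene (2 equiv)
Product: 28 2,2'-dibromo-4,4',6,6'-tetramethoxy-1,1'-biphenyl
Conditions: copper powder (5 equiv), DMF, 150 °C
Reagents that add atoms: none
Why: Classical Ullmann biaryl homocoupling takes place at the more reactive carbon–iodine bond and creates the tetra-ortho-substituted ring E–ring F axis without stereocontrol (racemic axis, unspecified in the target).

Step 16
Reactants: 26 1-bromo-3,5-dimethoxybenzene
Product: 30 2-bromo-4,6-dimethoxybenzaldehyde, via iminium chloride 29 (not isolated)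
Conditions: POCl3 (1.5 equiv), DMF, 0 to 90 °C; then ice/H2O
Reagents that add atoms: N,N-dimethylformamide CN(C)C=O; water O
Why: Vilsmeier–Haack formylation occurs ortho to bromine and para to methoxy, and the iminium salt is hydrolysed on work-up.

Step 17
Reactants: 31 2,4,6-trimethoxybenzaldehyde
Product: 33 2,4,6-trimethoxyphenol, via aryl formate 32 (not isolated)
Conditions: mCPBA (1.2 equiv), CH2Cl2, 0 °C to rt; then K2CO3 (0.2 equiv), MeOH
Reagents that add atoms: 3-chloroperoxybenzoic acid OOC(=O)c1cccc(Cl)c1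
Why: Baeyer–Villiger (Dakin-type) oxidation of the electron-rich aldehyde followed by formate methanolysis gives the phenol.

Step 18
Reactants: 30 2-bromo-4,6-dimethoxybenzaldehyde; 33 2,4,6-trimethoxyphenol
Product: 34 2,4-dimethoxy-6-(2,4,6-trimethoxyphenoxy)benzaldehyde
Conditions: CuI (10 mol%), picolinic acid (20 mol%), K3PO4 (2 equiv), DMSO, 90 °C
Reagents that add atoms: none
Why: Ullmann diaryl ether coupling of the hindered phenol with a bromide that is activated by the ortho formyl group.

Step 19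
Reactants: 34 2,4-dimethoxy-6-(2,4,6-trimethoxyphenoxy)benzaldehyde
Product: 36 2,4-dimethoxy-6-(2,4,6-trimethoxyphenoxy)phenol, via aryl formate 35 (not isolated)
Conditions: mCPBA (1.2 equiv), CH2Cl2, 0 °C to rt; then K2CO3 (0.2 equiv), MeOH
Reagents that add atoms: 3-chloroperoxybenzoic acid OOC(=O)c1cccc(Cl)c1
Why: Baeyer–Villiger oxidation of the 2,4,6-trioxygenated benzaldehyde and methanolysis unmask the ring G phenol between the methoxy and aryloxy groups.

Step 20
Reactants: 28 2,2'-dibromo-4,4',6,6'-tetramethoxy-1,1'-biphenyl (3 equiv); 36 2,4-dimethoxy-6-(2,4,6-trimethoxyphenoxy)phenol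
Product: 37 2-bromo-2'-[2,4-dimethoxy-6-(2,4,6-trimethoxyphenoxy)phenoxy]-4,4',6,6'-tetramethoxy-1,1'-biphenyl
Conditions: CuI (20 mol%), 2,2,6,6-tetramethylheptane-3,5-dione (40 mol%), Cs2CO3 (2 equiv), NMP, 120 °C
Reagents that add atoms: none
Why: Ullmann diaryl ether coupling with a diketone ligand that suits electron-rich, ortho-substituted partners, a threefold excess of the symmetric dibromide (recovered) ensuring mono-etherification.

Step 21
Reactants: 25 rings A–D phenol; 37 E–F–G–H bromide
Product: 38 fully protected octamer (14 OMe; 1 OBn; 1 O-iPr)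
Conditions: CuI (30 mol%), 2,2,6,6-tetramethylheptane-3,5-dione (60 mol%), Cs2CO3 (2 equiv), NMP, 120 °C, argon
Reagents that add atoms: none
Why: Convergent Ullmann diaryl ether coupling joins the 2,6-dioxygenated phenol of ring D to the remaining bromide on ring E, neither fragment carrying another free OH or halide.

Step 22
Reactants: 38 fully protected octamer
Product: 39 CNP0192765.0
Conditions: BBr3 (40 equiv), CH2Cl2, −78 °C to rt; H2O; reversed-phase purification under argon
Reagents that add atoms: none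
Why: Exhaustive Lewis-acid dealkylation cleaves the fourteen methyl ethers, the benzyl ether and the isopropyl ether, while the diaryl ether, dibenzofuran and dioxin C–O bonds are inert to BBr3.

## Compound list

1 | 3,5-dimethoxybenzaldehyde | COc1cc(C=O)cc(OC)c1 | starting material
2 | 2,6-dibromo-3,5-dimethoxybenzaldehyde | O=Cc1c(Br)c(OC)cc(OC)c1Br | intermediate
3 | 4-bromo-3,5-dimethoxybenzoic acid | COc1cc(C(=O)O)cc(OC)c1Br | starting material
4 | lithium 4-bromo-3,5-dimethoxybenzoate | [Li+].COc1cc(C(=O)[O-])cc(OC)c1Br | intermediate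
5 | dilithium 1-(4-bromo-3,5-dimethoxyphenyl)ethane-1,1-diolate | [Li+].[Li+].COc1cc(C(C)([O-])[O-])cc(OC)c1Br | intermediate
6 | 1-(4-bromo-3,5-dimethoxyphenyl)ethanone | CC(=O)c1cc(OC)c(Br)c(OC)c1 | intermediate
7 | 1-(4-bromo-3,5-dihydroxyphenyl)ethanone | CC(=O)c1cc(O)c(Br)c(O)c1 | intermediate
8 | 1-(4-bromo-3-hydroxy-5-isopropoxyphenyl)ethanone | CC(=O)c1cc(O)c(Br)c(OC(C)C)c1 | intermediate
9 | 2-(5-acetyl-2-bromo-3-isopropoxyphenoxy)-6-bromo-3,5-dimethoxybenzaldehyde | O=Cc1c(Br)c(OC)cc(OC)c1Oc1cc(C(C)=O)cc(OC(C)C)c1Br | intermediate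
10 | 2-(5-acetyl-2-bromo-3-isopropoxyphenoxy)-6-bromo-3,5-dimethoxyphenyl formate | O=COc1c(Br)c(OC)cc(OC)c1Oc1cc(C(C)=O)cc(OC(C)C)c1Br | intermediate
11 | 2-(5-acetyl-2-bromo-3-isopropoxyphenoxy)-6-bromo-3,5-dimethoxyphenol | Oc1c(Br)c(OC)cc(OC)c1Oc1cc(C(C)=O)cc(OC(C)C)c1Br | intermediate
12 | 1-(6-bromo-4-isopropoxy-7,9-dimethoxydibenzo[b,e][1,4]dioxin-2-yl)ethanone | CC(=O)c1cc(OC(C)C)c2Oc3c(Br)c(OC)cc(OC)c3Oc2c1 | intermediate
13 | 6-bromo-4-isopropoxy-7,9-dimethoxydibenzo[b,e][1,4]dioxin-2-yl acetate | CC(=O)Oc1cc(OC(C)C)c2Oc3c(Br)c(OC)cc(OC)c3Oc2c1 | intermediate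
14 | 6-bromo-4-isopropoxy-7,9-dimethoxydibenzo[b,e][1,4]dioxin-2-ol | Oc1cc(OC(C)C)c2Oc3c(Br)c(OC)cc(OC)c3Oc2c1 | intermediate
15 | 2-methoxy-1,4-benzoquinone | COC1=CC(=O)C=CC1=O | starting material
16 | 2-(6-bromo-2-hydroxy-4-isopropoxy-7,9-dimethoxydibenzo[b,e][1,4]dioxin-1-yl)-5-methoxybenzene-1,4-diol | COc1cc(O)c(cc1O)-c1c(O)cc(OC(C)C)c2Oc3c(Br)c(OC)cc(OC)c3Oc12 | intermediate
17 | 2-(6-bromo-2-hydroxy-4-isopropoxy-7,9-dimethoxydibenzo[b,e][1,4]dioxin-1-yl)-5-methoxy-1,4-benzoquinone | COC1=CC(=O)C(=CC1=O)c1c(O)cc(OC(C)C)c2Oc3c(Br)c(OC)cc(OC)c3Oc12 | intermediate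
18 | pentacyclic B–C–D quinone (dibenzofuran-1,4-dione; 3-OMe; 7-O-iPr; ring D: Br next to the O on C-8, then OMe, H, OMe) | COC1=CC(=O)c2c(oc3cc(OC(C)C)c4Oc5c(Br)c(OC)cc(OC)c5Oc4c23)C1=O | intermediate
19 | pentacyclic B–C–D hydroquinone (1,4-di-OH; 3-OMe; 7-O-iPr; ring D bromide) | COc1cc(O)c2c(oc3cc(OC(C)C)c4Oc5c(Br)c(OC)cc(OC)c5Oc4c23)c1O | intermediate
20 | 1-O-benzyl ether of 19 (4-OH free) | COc1cc(OCc2ccccc2)c2c(oc3cc(OC(C)C)c4Oc5c(Br)c(OC)cc(OC)c5Oc4c23)c1O | intermediate
21 | 3,5-dimethoxyphenylboronic acid | COc1cc(OC)cc(B(O)O)c1 | starting material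
22 | 4-O-(3,5-dimethoxyphenyl) ether of 20 (rings A–D bromide) | COc1cc(OCc2ccccc2)c2c(oc3cc(OC(C)C)c4Oc5c(Br)c(OC)cc(OC)c5Oc4c23)c1Oc1cc(OC)cc(OC)c1 | intermediate
23 | ring D aryllithium from 22 | COc1cc(OCc2ccccc2)c2c(oc3cc(OC(C)C)c4Oc5c([Li])c(OC)cc(OC)c5Oc4c23)c1Oc1cc(OC)cc(OC)c1 | intermediate
24 | lithium trimethoxy(aryl)borate from 23 | [Li+].COc1cc(OCc2ccccc2)c2c(oc3cc(OC(C)C)c4Oc5c([B-](OC)(OC)OC)c(OC)cc(OC)c5Oc4c23)c1Oc1cc(OC)cc(OC)c1 | intermediate
25 | rings A–D phenol (ring D OH in place of the Br of 22) | COc1cc(OCc2ccccc2)c2c(oc3cc(OC(C)C)c4Oc5c(O)c(OC)cc(OC)c5Oc4c23)c1Oc1cc(OC)cc(OC)c1 | intermediate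
26 | 1-bromo-3,5-dimethoxybenzene | COc1cc(Br)cc(OC)c1 | starting material
27 | 1-bromo-2-iodo-3,5-dimethoxybenzene | COc1cc(OC)c(I)c(Br)c1 | intermediate
28 | 2,2'-dibromo-4,4',6,6'-tetramethoxy-1,1'-biphenyl (racemic axis) | COc1cc(OC)c(c(Br)c1)-c1c(Br)cc(OC)cc1OC | intermediate
29 | N-[(2-bromo-4,6-dimethoxyphenyl)methylene]-N-methylmethanaminium chloride | [Cl-].C[N+](C)=Cc1c(Br)cc(OC)cc1OC | intermediate
30 | 2-bromo-4,6-dimethoxybenzaldehyde | O=Cc1c(Br)cc(OC)cc1OC | intermediate
31 | 2,4,6-trimethoxybenzaldehyde | COc1cc(OC)c(C=O)c(OC)c1 | starting material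
32 | 2,4,6-trimethoxyphenyl formate | COc1cc(OC)c(OC=O)c(OC)c1 | intermediate
33 | 2,4,6-trimethoxyphenol | COc1cc(OC)c(O)c(OC)c1 | intermediate
34 | 2,4-dimethoxy-6-(2,4,6-trimethoxyphenoxy)benzaldehyde | O=Cc1c(OC)cc(OC)cc1Oc1c(OC)cc(OC)cc1OC | intermediate
35 | 2,4-dimethoxy-6-(2,4,6-trimethoxyphenoxy)phenyl formate | O=COc1c(OC)cc(OC)cc1Oc1c(OC)cc(OC)cc1OC | intermediate
36 | 2,4-dimethoxy-6-(2,4,6-trimethoxyphenoxy)phenol | Oc1c(OC)cc(OC)cc1Oc1c(OC)cc(OC)cc1OC | intermediate
37 | 2-bromo-2'-[2,4-dimethoxy-6-(2,4,6-trimethoxyphenoxy)phenoxy]-4,4',6,6'-tetramethoxy-1,1'-biphenyl (racemic axis) | COc1cc(OC)c(c(Br)c1)-c1c(OC)cc(OC)cc1Oc1c(OC)cc(OC)cc1Oc1c(OC)cc(OC)cc1OC | intermediate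
38 | fully protected octamer (ether of the ring D oxygen of 25 with the ring E carbon of 37; 14 OMe, 1 OBn, 1 O-iPr) | COc1cc(OCc2ccccc2)c2c(oc3cc(OC(C)C)c4Oc5c(Oc6cc(OC)cc(OC)c6-c6c(OC)cc(OC)cc6Oc6c(OC)cc(OC)cc6Oc6c(OC)cc(OC)cc6OC)c(OC)cc(OC)c5Oc4c23)c1Oc1cc(OC)cc(OC)c1 | intermediate
39 | CNP0192765.0 | Oc1cc(O)cc(Oc2c(O)cc(O)c3c2oc2cc(O)c4c(c23)Oc2c(O)cc(O)c(Oc3cc(O)cc(O)c3-c3c(O)cc(O)cc3Oc3c(O)cc(O)cc3Oc3c(O)cc(O)cc3O)c2O4)c1 | target

## Summary

Total steps: 22. Longest linear sequence: 14 steps (steps 2–13, then 21 and 22, from 3).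

**Steps most likely to fail**

Step 9 (key Michael addition; risks are attack through the other ortho carbon of ring C, competing arylation by ring D, and redox scrambling between adduct and quinone). The fallback sets out from 14 and comes back at 17. Phenol 14 is converted into its sodium phenolate (NaH, THF, −40 °C) and treated with 2-bromo-5-methoxy-1,4-benzoquinone F1, prepared by (NH4)2Ce(NO3)6 oxidation of commercial 1-bromo-2,4,5-trimethoxybenzene in aqueous MeCN. Under basic conditions only the phenolate ring is nucleophilic, and the Michael addition is followed by loss of bromide, so the quinone oxidation level is kept. Aryl-quinone 17 is obtained directly and is then cyclised and reduced as in step 10.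

Step 21 (union of two large fragments through an ether flanked by three ortho substituents). The fallback sets out from 37 (with 25) and comes back at 38. Bromide 37 is turned (n-BuLi, THF, −78 °C; B(OiPr)3; aqueous NH4Cl) into the E–F–G–H boronic acid F2. With 4-(diacetoxyiodo)anisole and BF3·OEt2 (CH2Cl2, −78 °C to rt, then aqueous NaBF4) this gives the aryl(4-methoxyphenyl)iodonium tetrafluoroborate F3. Phenol 25 is then O-arylated without any transition metal (t-BuOK, THF, 0 °C to rt); the ortho-substituted, less electron-rich aryl group of F3 is transferred and 4-iodoanisole is released, giving 38.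

Step 22 (sixteen dealkylations; the free polyphenol is air-sensitive and hard to purify, and the ring E–ring F 2,2'-diol may cyclise in acid). The fallback sets out from 38 and comes back at 39. The crude BBr3 reaction mixture is not worked up to the free phenol but concentrated and peracetylated (Ac2O, pyridine, DMAP) to the hexadecaacetate of the target F4, which is stable and can be purified on silica. Oxygen-free methanolysis (NaOMe cat., degassed MeOH, 0 °C, then acidic resin) then releases 39 under mild, non-acidic conditions.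

Further compounds
F1 | step 9 | 2-bromo-5-methoxy-1,4-benzoquinone | COC1=CC(=O)C(Br)=CC1=O
F2 | step 21 | {2'-[2,4-dimethoxy-6-(2,4,6-trimethoxyphenoxy)phenoxy]-4,4',6,6'-tetramethoxy-1,1'-biphenyl-2-yl}boronic acid | COc1cc(OC)c(c(B(O)O)c1)-c1c(OC)cc(OC)cc1Oc1c(OC)cc(OC)cc1Oc1c(OC)cc(OC)cc1OC
F3 | step 21 | {2'-[2,4-dimethoxy-6-(2,4,6-trimethoxyphenoxy)phenoxy]-4,4',6,6'-tetramethoxy-1,1'-biphenyl-2-yl}(4-methoxyphenyl)iodonium tetrafluoroborate | COc1ccc(cc1)[I+]c1cc(OC)cc(OC)c1-c1c(OC)cc(OC)cc1Oc1c(OC)cc(OC)cc1Oc1c(OC)cc(OC)cc1OC.F[B-](F)(F)F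
F4 | step 22 | hexadecaacetate of CNP0192765.0 | CC(=O)Oc1cc(OC(C)=O)cc(Oc2c(OC(C)=O)cc(OC(C)=O)c3c2oc2cc(OC(C)=O)c4c(c23)Oc2c(OC(C)=O)cc(OC(C)=O)c(Oc3cc(OC(C)=O)cc(OC(C)=O)c3-c3c(OC(C)=O)cc(OC(C)=O)cc3Oc3c(OC(C)=O)cc(OC(C)=O)cc3Oc3c(OC(C)=O)cc(OC(C)=O)cc3OC(C)=O)c2O4)c1
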